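**Remark on the chemistry:** the target has no stereocentre and its structure specifies no axial configuration, so the hindered ring A–ring B and C1–C7 axes are not controlled. 4-Iodophenol is taken as the source of all three 4-oxyphenyl units.

## Analysis of the target

Selaginellin F is built on a central benzene, ring A, with four contiguous substituents: a hydroxymethyl group at C5, a (4-hydroxyphenyl)ethynyl group at C6, the methide carbon C7 on C1, and a 2,4-dihydroxyphenyl ring (ring B) at C2. C3 and C4 carry hydrogen. C7 is the exocyclic carbon of a p-quinone methide and also bears a 4-hydroxyphenyl group, so the C7 unit is the dehydrated form of a bis(4-hydroxyphenyl)carbinol. There is no stereocentre, and because the quinoid ring is symmetrical the C7 double bond has no geometric isomers. The sensitive groups are the electrophilic quinone methide, four phenols (two of them on the electron-rich ring B), a primary benzylic alcohol, and a diarylalkyne ortho to C7 that can accept a heteroatom nucleophile sitting on C7. The difficulty is steric and regiochemical: C1 lies between a biaryl bond and an alkyne and must end up bonded to a fully substituted carbon, and ring B needs an oxygen ortho to that crowded biaryl bond. The plan rests on the chain O–C2(ring B)–C1(ring B)–C2(ring A)–C1(ring A)–C7, which is the six-membered ring of a 6H-benzo[c]chromen-6-one when C7 is a carboxyl carbon. Such a lactone can be closed from a biaryl-2-carboxylic acid onto a symmetrical 4-oxygenated phenyl ring, and it then leaves C7 as an acyl donor for two identical 4-oxyphenyl nucleophiles.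

## Retrosynthetic reasoning

**17 to 15 (through 16).** No skeletal bond is cut. The quinone methide of 17 is the dehydrated form of a C7 carbinol, so 17 is taken back to the triaryl carbinol 15, in which the three 4-oxyphenyl oxygens are acetal-protected. The forward step must remove three acetals and ionise the C7–OH bond in one acidic operation, passing through the free carbinol 16, without touching the C5 hydroxymethyl group or the alkyne.

**15 to 13 and 9 (through 14).** Both C7–aryl bonds are cut. The two aryl groups on C7 are identical, so they can come from two additions of one aryllithium, 14 (made from iodide 9), to a carboxyl derivative at C7. That derivative is lactone 13, whose leaving group is the ring B 2-oxygen; opening it frees that phenol without a separate deprotection. An excess of 14 is also expected to strip both pivalate esters, so one operation exposes every oxygen except the three acetals.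

**13 to 8 and 12.** The C6–C(sp) bond is cut. An alkyne would not survive an oxidative radical cyclisation next to a carboxyl group, so it is introduced after the lactone is in place, by coupling bromide 8 with the terminal alkyne 12. The bromine at C6 is present in the commercial ring A building block, so no halogenation step is needed.

**8 to 7 (key disconnection).** The ring B C2–O bond is cut, which leads back to the biaryl acid 7 with a plain 4-pivaloyloxyphenyl ring. Cutting here means ring B can be introduced as a cheap para-substituted phenyl group and its ortho oxygen placed by the C7 carboxyl itself, with no regiochemical choice because the two ortho carbons are equivalent. The forward step must remove one C–H and one O–H hydrogen and form the C–O bond without decarboxylation and without attack at the ipso carbon.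

**7 to 6 to 5.** The C5 benzylic C–O bond is taken back to a C–Br bond (6) and then to the C–H bond of a methyl group (5). The methyl group is the only benzylic position in 5, so a radical bromination followed by displacement with a hindered carboxylate installs the protected hydroxymethyl group in two steps.

**5 to 4 and 3.** The ring A C2–ring B bond is cut. Acid 4 has a single free position ortho to its carboxyl group, so a carboxylate-directed C–H arylation with aryl iodide 3 can only give the required 1,2,3,6-substitution pattern. The biaryl bond is thus made while C1 carries only a flat carboxyl group.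

**Building blocks.** Ester 3 comes from 1 and 2 by acylation. Alkyne 12 comes from 11 by desilylation, 11 from 9 and 10 by cross-coupling, and 9 from 1 by acetal formation. Phenol 1 therefore supplies ring B, both C7 aryl groups and the alkyne aryl group.

## Alternatives that were turned down

**Alternative 1:** Ring A is disconnected at C6–C(alkyne) and C1–C7 at once. A C1–C6 aryne is generated from 2-iodo-3-[(4-methoxybenzyl)oxy]-6-[(methoxymethoxy)methyl]phenyl 4-chlorobenzenesulfonate A2 by halogen–magnesium exchange and loss of the sulfonate. The alkynylmagnesium chloride A3 adds at C6, remote from the C2 ether oxygen, and the resulting C1 arylmagnesium is captured by bis[4-(methoxymethoxy)phenyl]methanone A4 to give the triaryl carbinol A1.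
- For: two skeletal C–C bonds and the whole C7 unit are formed in one flask; the regiochemistry of addition to 3-alkoxy arynes is dependable; the route is more convergent than the chosen one, and on this point it is the stronger plan.
- Against: the aryne is substituted on both sides, so A3 must enter next to the C5 side chain. The C1 arylmagnesium, flanked by an ether and an alkyne, must then add to an electron-rich diaryl ketone, where protonation and electron transfer compete. Ring B is still missing in A1: it has to be attached at C2, directly beside the fully substituted C7, by cross-coupling with a 2,4-dioxygenated arylboron partner that protodeboronates readily, and the acid-labile carbinol must be carried through ether cleavage, triflation and that coupling.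
- Comparison: the chosen strategy forms the crowded biaryl bond first, when C1 bears only a carboxyl group, needs no cross-coupling next to C7, and obtains the ring B ortho oxygen from a C–H bond.

**Alternative 2:** Ring A itself is disconnected into a 1,3-diyne and an alkyne joined by an ester tether, as in the triyne A6. Heating A6 in a saturated cycloalkane solvent triggers a hexadehydro-Diels–Alder reaction that forms C5–C6 and C1–C2 and closes ring A and a phthalide; the C3–C4 aryne then takes two hydrogen atoms from the solvent to give phthalide A5.
- For: all four substituents of ring A are placed by the tether, with no directing-group or selectivity question; the crowded C1–C2 and C1–C7 neighbourhood is assembled intramolecularly without reagents; the C7 carbon is already quaternary. On regiochemical certainty it is stronger than the chosen plan.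
- Against: the aryne sits next to C2, whose ring B carries an ortho pivalate within reach, so intramolecular trapping competes with the slow bimolecular double hydrogen transfer. The doubly benzylic, propargylic methyl ether may ionise at the cyclisation temperature. After the cascade the C6 carbonyl carbon must still be converted into an arylalkyne by partial reduction in the presence of two pivalates, one-carbon homologation and cross-coupling. A6 itself needs a multistep convergent synthesis.
- Comparison: the chosen route has three steps after its key step, and its key step has close precedent on the same ring system.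

**Alternative 3:** Ring A is disconnected into the unsaturated diazoketone A8 and the siloxyalkyne A9. Irradiation causes a Wolff rearrangement (C3–C4) to a vinylketene, which adds A9 (C6–C1 and C2–C3); the cyclobutenone opens and recloses by 6π electrocyclisation (C5–C6) to give the phenol A7, with a free hydroxyl at C6, a silyl ether at C2 and a diarylmethyl group at C1.
- For: the polarity of the ynol ether fixes the substitution pattern; the two oxygens are differentiated for sequential couplings; C7 is carried as a robust triarylmethane, so no acid-labile carbinol is present until the end. On the stability of C7 it is stronger than the chosen plan.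
- Against: both the alkyne at C6 and ring B at C2 must be attached by coupling of aryl triflates that flank the bulky diarylmethyl group, again with the fragile 2,4-dioxygenated arylboron partner. The C7–H bond must finally be oxidised to the methide in the presence of a resorcinol and a diarylalkyne. A8 and A9 are sensitive and take several steps each, and roughly eight steps follow the key step.
- Comparison: the chosen strategy introduces C7 at the carboxyl oxidation level, so no late oxidation is needed, and it avoids both hindered couplings.

Key step: step 5

## Route

**Step 1**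
Reactants: 1 4-iodophenol; 2 pivaloyl chloride
Product: 3 4-iodophenyl pivalate
Conditions: Et3N, DMAP (cat.), CH2Cl2, 0 °C to rt
Reagents that add atoms: none
Why: DMAP-catalysed acylation of a phenol by an acid chloride; the pivalate is chosen because it withstands hot AcOH, bromine radicals and the anode and keeps the ring electron-poor.

**Step 2**
Reactants: 4 2-bromo-3-methylbenzoic acid; 3 4-iodophenyl pivalate
Product: 5 2-bromo-3-methyl-6-[4-(pivaloyloxy)phenyl]benzoic acid
Conditions: Pd(OAc)2 (5 mol %), AgOAc (1.3 equiv), 3 (2 equiv), AcOH, 110 °C
Reagents that add atoms: none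
Why: Carboxylate-directed ortho C–H arylation: the bound carboxylate guides divalent palladium to the only free ortho C–H bond (C6), the aryl iodide adds to give tetravalent palladium, and reductive elimination forms the biaryl bond while AgOAc removes iodide. Zerovalent palladium is not on the cycle, so the C–Br bond should stay intact.

**Step 3**
Reactants: 5 2-bromo-3-methyl-6-[4-(pivaloyloxy)phenyl]benzoic acid
Product: 6 2-bromo-3-(bromomethyl)-6-[4-(pivaloyloxy)phenyl]benzoic acid
Conditions: NBS (1.05 equiv), AIBN (cat.), PhCl, 85 °C
Reagents that add atoms: N-bromosuccinimide, O=C1CCC(=O)N1Br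
Why: Wohl–Ziegler bromination; the C3 methyl group holds the only benzylic C–H bonds, one equivalent of NBS limits dibromination, and the tert-butyl C–H bonds and the free acid are inert to bromine radicals.

**Step 4**
Reactants: 6 2-bromo-3-(bromomethyl)-6-[4-(pivaloyloxy)phenyl]benzoic acid
Product: 7 2-bromo-3-(pivaloyloxymethyl)-6-[4-(pivaloyloxy)phenyl]benzoic acid
Conditions: CsO2CC(CH3)3 (5 equiv), DMF, rt; then 1 M HCl (work-up)
Reagents that add atoms: caesium pivalate, CC(C)(C)C(=O)[O-].[Cs+]
Why: SN2 displacement of a primary benzylic bromide by a carboxylate in a dipolar aprotic solvent; the fivefold excess of the more basic pivalate should outcompete the substrate's own, less basic arenecarboxylate, and the meta relationship of CO2H and CH2Br excludes lactone formation.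

**Step 5**
Reactants: 7 2-bromo-3-(pivaloyloxymethyl)-6-[4-(pivaloyloxy)phenyl]benzoic acid
Product: 8 7-bromo-6-oxo-8-(pivaloyloxymethyl)-6H-benzo[c]chromen-3-yl pivalate
Conditions: graphite anode, Pt cathode, undivided cell, n-Bu4NBF4, MeOH–MeCN, constant current (about 2.5 F per mol), rt
Reagents that add atoms: none
Why: The acid is deprotonated by methoxide formed at the cathode, and the carboxylate is oxidised at the graphite anode to an aroyloxy radical (Kolbe-type one-electron oxidation). The radical oxygen adds to the ortho carbon of the neighbouring 4-pivaloyloxyphenyl ring, and the cyclohexadienyl radical loses a second electron and a proton to rearomatise; the cathode turns the protons into H2, so no chemical oxidant is needed and the bulk stays near neutral, which protects the aryl pivalate and the new aryl lactone from methanolysis. The closest known reaction is the anodic dehydrogenative lactonisation of biaryl-2-carboxylic acids to 6H-benzo[c]chromen-6-ones in this medium. The pyranone ring closes by radical C–O bond formation in the 6-endo mode, the oxygen bonding to C2 of ring B. No stereocentre is formed. The step needs ortho over ipso attack and cyclisation over loss of CO2: the para oxygen is an ester, a weak donor that cannot be dealkylated, so the dearomatising spiro pathway known for para-alkoxy biaryls gains little, and a spiro radical that does form can shift its acyloxy group to the ortho carbon and reach the same product, while aroyloxy radicals lose CO2 more slowly than they add to a ring held at bonding distance. The two ortho carbons of ring B are equivalent, so one lactone should result, and the electron-poor bromo-substituted ring A and the benzylic pivalate should not be oxidised at the potential of the carboxylate.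

**Step 6**
Reactants: 1 4-iodophenol
Product: 9 1-iodo-4-(methoxymethoxy)benzene
Conditions: MOMCl, i-Pr2NEt, CH2Cl2, 0 °C to rt
Reagents that add atoms: chloromethyl methyl ether, COCCl
Why: O-Alkylation of the phenol by the α-chloro ether (acetal formation); the MOM ether withstands organolithium reagents, amines and palladium catalysis and is removed in the final acid step.

**Step 7**
Reactants: 9 1-iodo-4-(methoxymethoxy)benzene; 10 ethynyltrimethylsilane
Product: 11 {[4-(methoxymethoxy)phenyl]ethynyl}trimethylsilane
Conditions: PdCl2(PPh3)2 (2 mol %), CuI (4 mol %), Et3N, THF, rt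
Reagents that add atoms: none
Why: Sonogashira coupling of an aryl iodide with a terminal alkyne at room temperature; the silyl group blocks the second alkyne terminus.

**Step 8**
Reactants: 11 {[4-(methoxymethoxy)phenyl]ethynyl}trimethylsilane
Product: 12 1-ethynyl-4-(methoxymethoxy)benzene
Conditions: K2CO3 (0.2 equiv), MeOH, rt
Reagents that add atoms: none
Why: Base-catalysed protodesilylation of an alkynylsilane by methoxide; the MOM ether is stable to these conditions.

**Step 9**
Reactants: 8 7-bromo-6-oxo-8-(pivaloyloxymethyl)-6H-benzo[c]chromen-3-yl pivalate; 12 1-ethynyl-4-(methoxymethoxy)benzene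
Product: 13 7-{[4-(methoxymethoxy)phenyl]ethynyl}-6-oxo-8-(pivaloyloxymethyl)-6H-benzo[c]chromen-3-yl pivalate
Conditions: PdCl2(PhCN)2 (3 mol %), P(t-Bu)3·HBF4 (6 mol %), CuI (2 mol %), i-Pr2NH, 1,4-dioxane, rt to 50 °C
Reagents that add atoms: none
Why: Sonogashira coupling of a di-ortho-substituted aryl bromide that is activated by the ortho lactone carbonyl; the bulky, electron-rich phosphine gives a monoligated zerovalent palladium that should insert near room temperature, and the hindered secondary amine should not open the aryl lactone or the pivalates.

**Step 10**
Reactants: 13 7-{[4-(methoxymethoxy)phenyl]ethynyl}-6-oxo-8-(pivaloyloxymethyl)-6H-benzo[c]chromen-3-yl pivalate; 9 1-iodo-4-(methoxymethoxy)benzene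
Product: 15 4-[2-{hydroxybis[4-(methoxymethoxy)phenyl]methyl}-4-(hydroxymethyl)-3-{[4-(methoxymethoxy)phenyl]ethynyl}phenyl]benzene-1,3-diol, via 4-(methoxymethoxy)phenyllithium 14 (not isolated)
Conditions: 9 (8 equiv), tert-butyllithium (16 equiv), THF, −78 °C; then 13, −78 to 0 °C; aq. NH4Cl
Reagents that add atoms: none
Why: Iodine–lithium exchange gives 14, and double addition of this aryllithium to the lactone follows: the first equivalent expels the ring B 2-phenoxide to leave a diaryl ketone, the second gives the tertiary alkoxide. Further equivalents attack both pivalate carbonyls and release the ring B 4-phenoxide and the C5 benzylic alkoxide; two equivalents of tert-butyllithium per iodide leave no alkyl iodide in the flask.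

**Step 11**
Reactants: 15 4-[2-{hydroxybis[4-(methoxymethoxy)phenyl]methyl}-4-(hydroxymethyl)-3-{[4-(methoxymethoxy)phenyl]ethynyl}phenyl]benzene-1,3-diol
Product: 17 Selaginellin F, via MOM-free triarylcarbinol 16 (not isolated)
Conditions: 2 M aq. HCl, MeOH–THF, rt to 40 °C; then NaHCO3 (work-up)
Reagents that add atoms: none
Why: Acid-catalysed acetal cleavage frees the three phenols, and the bis(4-hydroxyphenyl)carbinol ionises to a strongly stabilised triaryl cation that loses a phenolic proton to give the quinone methide, as in the formation of fuchsone-type dyes. The primary benzylic alcohol on the unactivated ring A should not ionise under these conditions.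

## Compound list

1 | 4-iodophenol | Oc1ccc(I)cc1 | starting material
2 | pivaloyl chloride | CC(C)(C)C(=O)Cl | starting material
3 | 4-iodophenyl pivalate | CC(C)(C)C(=O)Oc1ccc(I)cc1 | intermediate
4 | 2-bromo-3-methylbenzoic acid | Cc1cccc(C(=O)O)c1Br | starting material
5 | 2-bromo-3-methyl-6-[4-(pivaloyloxy)phenyl]benzoic acid | Cc1ccc(-c2ccc(OC(=O)C(C)(C)C)cc2)c(C(=O)O)c1Br | intermediate
6 | 2-bromo-3-(bromomethyl)-6-[4-(pivaloyloxy)phenyl]benzoic acid | BrCc1ccc(-c2ccc(OC(=O)C(C)(C)C)cc2)c(C(=O)O)c1Br | intermediate
7 | 2-bromo-3-(pivaloyloxymethyl)-6-[4-(pivaloyloxy)phenyl]benzoic acid | CC(C)(C)C(=O)OCc1ccc(-c2ccc(OC(=O)C(C)(C)C)cc2)c(C(=O)O)c1Br | intermediate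
8 | 7-bromo-6-oxo-8-(pivaloyloxymethyl)-6H-benzo[c]chromen-3-yl pivalate | O=C1Oc2cc(OC(=O)C(C)(C)C)ccc2-c2ccc(COC(=O)C(C)(C)C)c(Br)c21 | intermediate
9 | 1-iodo-4-(methoxymethoxy)benzene | COCOc1ccc(I)cc1 | intermediate
10 | ethynyltrimethylsilane | C#C[Si](C)(C)C | starting material
11 | {[4-(methoxymethoxy)phenyl]ethynyl}trimethylsilane | COCOc1ccc(C#C[Si](C)(C)C)cc1 | intermediate
12 | 1-ethynyl-4-(methoxymethoxy)benzene | COCOc1ccc(C#C)cc1 | intermediate
13 | 7-{[4-(methoxymethoxy)phenyl]ethynyl}-6-oxo-8-(pivaloyloxymethyl)-6H-benzo[c]chromen-3-yl pivalate | O=C1Oc2cc(OC(=O)C(C)(C)C)ccc2-c2ccc(COC(=O)C(C)(C)C)c(C#Cc3ccc(OCOC)cc3)c21 | intermediate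
14 | 4-(methoxymethoxy)phenyllithium | [Li]c1ccc(OCOC)cc1 | intermediate (not isolated)
15 | 4-[2-{hydroxybis[4-(methoxymethoxy)phenyl]methyl}-4-(hydroxymethyl)-3-{[4-(methoxymethoxy)phenyl]ethynyl}phenyl]benzene-1,3-diol | OCc1ccc(-c2ccc(O)cc2O)c(C(O)(c2ccc(OCOC)cc2)c2ccc(OCOC)cc2)c1C#Cc1ccc(OCOC)cc1 | intermediate
16 | 4-{2-[hydroxybis(4-hydroxyphenyl)methyl]-4-(hydroxymethyl)-3-[(4-hydroxyphenyl)ethynyl]phenyl}benzene-1,3-diol | OCc1ccc(-c2ccc(O)cc2O)c(C(O)(c2ccc(O)cc2)c2ccc(O)cc2)c1C#Cc1ccc(O)cc1 | intermediate (not isolated)
17 | Selaginellin F | O=C1C=CC(=C(c2ccc(O)cc2)c2c(-c3ccc(O)cc3O)ccc(CO)c2C#Cc2ccc(O)cc2)C=C1 | target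

## Step count and risk

Total step count: 11. Longest linear sequence: 8 steps (steps 1, 2, 3, 4, 5, 9, 10 and 11, from 4-iodophenol to the target).

**Step 5 (key step).** The twisted 2,6-disubstituted aroyloxy radical may lose CO2 before it reaches ring B, and ipso attack followed by methanolytic loss of the pivaloyl group would give a dearomatised spirolactone. Fallback: from 7, the C–O bond is formed by an organometallic rather than a radical pathway, using Pd(OAc)2 (10 mol %), PhI(OAc)2, N-acetylglycine and KOAc in t-BuOH at 80 °C. The carboxylate directs palladation of the ring B ortho C–H bond, the palladacycle is oxidised to tetravalent palladium, and C–O reductive elimination gives the lactone. No free oxygen radical is formed, so neither decarboxylation nor ipso attack applies, and the C–Br bond is safe because zerovalent palladium is not formed. This returns the route at 8 without a new compound.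

**Step 11.** The C7 cation may be captured by the neighbouring ring B 2-hydroxyl (closure of a six-membered cyclic ether) instead of losing a proton to the quinone methide, and the released formaldehyde acetal may alkylate the resorcinol ring. Fallback: from 15, the acid treatment is run to completion and the closed isomer is isolated, 6,6-bis(4-hydroxyphenyl)-8-(hydroxymethyl)-7-[(4-hydroxyphenyl)ethynyl]-6H-benzo[c]chromen-3-ol F1. This phenolic triarylmethyl aryl ether is then opened with DBU in THF at 0 °C: the 4-phenoxide expels the ring B aryloxide in an E1cB elimination, the ring opening known for phenolphthalein-type lactones and phenolic α-aryl ethers. The quinone methide phenolate is neutralised cold with a NaH2PO4 buffer and extracted at once, which returns the route at 17.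

**Step 10.** The reaction may stall after the first addition, because the ring B phenoxide can close onto the ketone as a lactol alkoxide. The hindered benzylic pivalate may be cleaved incompletely, and on warming the tertiary alkoxide may add across the ortho alkyne. Fallback: from 13, the aryl group is delivered as the organocerium reagent made from 14 and anhydrous CeCl3 in THF at −78 °C, and the mixture is quenched cold. The lactone is converted into the carbinol and the aryl pivalate is cleaved, while the benzylic ester is expected to survive, giving [4-(2,4-dihydroxyphenyl)-3-{hydroxybis[4-(methoxymethoxy)phenyl]methyl}-2-{[4-(methoxymethoxy)phenyl]ethynyl}phenyl]methyl pivalate F2. Its ester is then removed reductively with i-Bu2AlH in CH2Cl2 at −78 °C, which returns the route at 15.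

**Step 2.** The 2,6-disubstituted product acid may undergo silver-assisted protodecarboxylation at 110 °C, or the ortho bromine may slow palladation so that conversion stalls. Fallback: from 4, carboxylate-directed ortho-iodination (Pd(OAc)2, PhI(OAc)2, I2, DMF) gives 2-bromo-6-iodo-3-methylbenzoic acid F3. Suzuki–Miyaura coupling at its less hindered, more reactive C–I bond (Pd(PPh3)4, CsF, 1,4-dioxane, 80 °C) with 4-(4,4,5,5-tetramethyl-1,3,2-dioxaborolan-2-yl)phenyl pivalate F4, made from the commercial phenol boronate and 2 with Et3N, returns the route at 5.

**Step 4.** The substrate's own carboxylate may be alkylated by the benzylic bromide of a second molecule, giving oligomeric esters. Fallback: from 5, the acid is masked with tert-butyl 2,2,2-trichloroacetimidate (cyclohexane–CH2Cl2, rt) as tert-butyl 2-bromo-3-methyl-6-[4-(pivaloyloxy)phenyl]benzoate F5. NBS and AIBN give tert-butyl 2-bromo-3-(bromomethyl)-6-[4-(pivaloyloxy)phenyl]benzoate F6, and CsO2CC(CH3)3 in DMF gives tert-butyl 2-bromo-3-(pivaloyloxymethyl)-6-[4-(pivaloyloxy)phenyl]benzoate F7. CF3CO2H in CH2Cl2 then cleaves only the tert-butyl ester and returns the route at 7.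

**Step 9.** Slow oxidative addition at the di-ortho-substituted C–Br bond would let copper-mediated homocoupling of the alkyne and amine attack on the aryl ester compete. Fallback: from 12, deprotonation with n-butyllithium and transmetalation with ZnCl2 in THF gives chloro{[4-(methoxymethoxy)phenyl]ethynyl}zinc F8. Negishi coupling of F8 with 8 (Pd(P(t-Bu)3)2, THF, rt to 50 °C) uses no copper and no amine, and the alkynylzinc does not add to esters; this returns the route at 13.

## Further compounds

F0 | step 5 | none | none
F1 | step 11 | 6,6-bis(4-hydroxyphenyl)-8-(hydroxymethyl)-7-[(4-hydroxyphenyl)ethynyl]-6H-benzo[c]chromen-3-ol | OCc1ccc2-c3ccc(O)cc3OC(c3ccc(O)cc3)(c3ccc(O)cc3)c2c1C#Cc1ccc(O)cc1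
F2 | step 10 | [4-(2,4-dihydroxyphenyl)-3-{hydroxybis[4-(methoxymethoxy)phenyl]methyl}-2-{[4-(methoxymethoxy)phenyl]ethynyl}phenyl]methyl pivalate | CC(C)(C)C(=O)OCc1ccc(-c2ccc(O)cc2O)c(C(O)(c2ccc(OCOC)cc2)c2ccc(OCOC)cc2)c1C#Cc1ccc(OCOC)cc1
F3 | step 2 | 2-bromo-6-iodo-3-methylbenzoic acid | Cc1ccc(I)c(C(=O)O)c1Br
F4 | step 2 | 4-(4,4,5,5-tetramethyl-1,3,2-dioxaborolan-2-yl)phenyl pivalate | CC(C)(C)C(=O)Oc1ccc(B2OC(C)(C)C(C)(C)O2)cc1
F5 | step 4 | tert-butyl 2-bromo-3-methyl-6-[4-(pivaloyloxy)phenyl]benzoate | Cc1ccc(-c2ccc(OC(=O)C(C)(C)C)cc2)c(C(=O)OC(C)(C)C)c1Br
F6 | step 4 | tert-butyl 2-bromo-3-(bromomethyl)-6-[4-(pivaloyloxy)phenyl]benzoate | BrCc1ccc(-c2ccc(OC(=O)C(C)(C)C)cc2)c(C(=O)OC(C)(C)C)c1Br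
F7 | step 4 | tert-butyl 2-bromo-3-(pivaloyloxymethyl)-6-[4-(pivaloyloxy)phenyl]benzoate | CC(C)(C)C(=O)OCc1ccc(-c2ccc(OC(=O)C(C)(C)C)cc2)c(C(=O)OC(C)(C)C)c1Br
F8 | step 9 | chloro{[4-(methoxymethoxy)phenyl]ethynyl}zinc | COCOc1ccc(C#C[Zn]Cl)cc1
A1 | alternative 1 | {2-[(4-methoxybenzyl)oxy]-5-[(methoxymethoxy)methyl]-6-{[4-(methoxymethoxy)phenyl]ethynyl}phenyl}bis[4-(methoxymethoxy)phenyl]methanol | COCOCc1ccc(OCc2ccc(OC)cc2)c(C(O)(c2ccc(OCOC)cc2)c2ccc(OCOC)cc2)c1C#Cc1ccc(OCOC)cc1
A2 | alternative 1 | 2-iodo-3-[(4-methoxybenzyl)oxy]-6-[(methoxymethoxy)methyl]phenyl 4-chlorobenzenesulfonate | COCOCc1ccc(OCc2ccc(OC)cc2)c(I)c1OS(=O)(=O)c1ccc(Cl)cc1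
A3 | alternative 1 | chloro{[4-(methoxymethoxy)phenyl]ethynyl}magnesium | COCOc1ccc(C#C[Mg]Cl)cc1
A4 | alternative 1 | bis[4-(methoxymethoxy)phenyl]methanone | COCOc1ccc(C(=O)c2ccc(OCOC)cc2)cc1
A5 | alternative 2 | 4-(7-{methoxybis[4-(methoxymethoxy)phenyl]methyl}-1-oxo-1,3-dihydroisobenzofuran-6-yl)-1,3-phenylene dipivalate | O=C1OCc2ccc(-c3ccc(OC(=O)C(C)(C)C)cc3OC(=O)C(C)(C)C)c(C(OC)(c3ccc(OCOC)cc3)c3ccc(OCOC)cc3)c12
A6 | alternative 2 | 5-[2,4-bis(pivaloyloxy)phenyl]penta-2,4-diyn-1-yl 4-methoxy-4,4-bis[4-(methoxymethoxy)phenyl]but-2-ynoate | CC(C)(C)C(=O)Oc1ccc(C#CC#CCOC(=O)C#CC(OC)(c2ccc(OCOC)cc2)c2ccc(OCOC)cc2)c(OC(=O)C(C)(C)C)c1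
A7 | alternative 3 | 2-{bis[4-(methoxymethoxy)phenyl]methyl}-6-(tert-butyldimethylsilyloxymethyl)-3-(triisopropylsilyloxy)phenol | Oc1c(CO[Si](C)(C)C(C)(C)C)ccc(O[Si](C(C)C)(C(C)C)C(C)C)c1C(c1ccc(OCOC)cc1)c1ccc(OCOC)cc1
A8 | alternative 3 | (E)-5-(tert-butyldimethylsilyloxy)-1-diazopent-3-en-2-one | CC(C)(C)[Si](C)(C)OC/C=C/C(=O)C=[N+]=[N-]
A9 | alternative 3 | ({3,3-bis[4-(methoxymethoxy)phenyl]prop-1-yn-1-yl}oxy)triisopropylsilane | COCOc1ccc(C(C#CO[Si](C(C)C)(C(C)C)C(C)C)c2ccc(OCOC)cc2)cc1
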